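The amounts in the flask are those of the noon and winter runs: 0.30 M of starting material, the limiting reagent, with 2.00 equiv of coupling partner. The loading and the time differ.

common to all: starting material 0.30 M
- noon: coupling partner 2 equiv; precatalyst 0.7 mol%; run made earlier
- winter: coupling partner 2 equiv; precatalyst 1 mol%; run made earlier
- dawn: coupling partner 4 equiv; precatalyst 1.4 mol%; run made earlier
- flask: coupling partner 2.00 equiv; precatalyst 1.4 mol%; time 2.0 d

| run | time / h | target / % | starting material / % |
|---|---|---|---|
| noon | 3.00 | 0 | 102 |
| noon | 5.00 | 3 | 99 |
| noon | 8.00 | 2 | 93 |
| noon | 10.0 | 13 | 90 |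
| noon | 15.0 | 18 | 80 |
| noon | 25.0 | 40 | 63 |
| noon | 40.0 | 62 | 35 |
| winter | 6.00 | 8 | 97 |
| winter | 12.0 | 19 | 78 |
| winter | 15.0 | 26 | 75 |
| winter | 20.0 | 39 | 63 |
| winter | 30.0 | 62 | 40 |
| winter | 40.0 | 78 | 25 |
| dawn | 3.00 | 8 | 100 |
| dawn | 10.0 | 42 | 56 |
| dawn | 20.0 | 86 | 17 |
| dawn | 30.0 | 97 | 0 |
| dawn | 40.0 | 100 | 1 |

(each reading ± 2 percentage points)

- steps that have been proposed: starting material + free catalyst -> catalyst intermediate A; coupling partner + catalyst intermediate A -> catalyst intermediate B; catalyst intermediate B -> free catalyst + target; coupling partner <-> dormant form; coupling partner + precatalyst -> free catalyst + spent reagent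

- amount of target in the flask at 2.0 d, in percent of the starting material charged
- amount of starting material in the flask at 2.0 d, in percent of the starting material charged
- concentration of coupling partner at 2.0 d, in M

I fold loading and time into their product. The noon run at 40.0 h and the winter run at 30.0 h have products in the ratio 0.933, and each reads 62% of target. So I take the winter run's mean pace, 78% in 40.0 h at 1 mol%, and apply it to the flask's 1.4 mol% and 2.0 d. This gives 1.31, the charge count: how many charges of starting material the flask's catalyst turns over at the winter pace. Since the count exceeds one, I expect the flask to come close to full conversion, leaving about 0.300 M of coupling partner, free and dormant together; the runs read target and starting material, not coupling partner, so I give no split. One number is not enough: the dawn run at 20.0 h, with 4 equiv, has the noon product but reads 86% of target against the noon 62%.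

The forecast gives 98% of target, 1% of starting material and 0.26 M for c(coupling partner), taking the total “minus an unknown dormant share”.

The flask gives 96.6% of target, 3.36% of starting material and 0.117 M for c(coupling partner), beside 0.191 M of dormant form, whose exchange with coupling partner, both ways together and taken by itself, has a relaxation half-life of 0.187 d, shorter than the time.

    starting material + free catalyst → catalyst intermediate A (k = 0.0260 M⁻¹ s⁻¹)
    coupling partner + catalyst intermediate A → catalyst intermediate B (k = 0.0230 M⁻¹ s⁻¹)
    catalyst intermediate B → free catalyst + target (k = 0.0620 s⁻¹)
    coupling partner ⇌ dormant form (K = 1.40, k = 2.50 × 10⁻⁵ s⁻¹)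
    coupling partner + precatalyst → free catalyst + spent reagent (k = 1.50 × 10⁻⁵ M⁻¹ s⁻¹)

At 1.50 d the flask's count is 0.983, yet target stands at 84.8%, so in this flask the count reads high there, and the last part of the charge is the part to watch. With 0.84 mol% of precatalyst, the count falls to 0.786, which reads as 78.6% of target; that neighbour gives 83.2%.

The readings are calculated for an exercise.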